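**Retrosynthetic overview**
1. Target ⇐ 6β-acetylation/desilylation ⇐ C13 spiro-γ-lactone ⇐ catalyst-controlled Baeyer–Villiger desymmetrisation of a C13 spirocyclobutanone ⇐ dichloroketene [2+2] on a 13-methylene oxolane ⇐ C9 spirolactone ⇐ 9α,11-epoxide + malonate.
2. The epoxide comes from the C9 ketone (methylenation, α-face epoxidation) of a 6β-silyloxy trans-decalin; the 6β-oxygen comes from hydride reduction of the C6 ketone.
3. Feature used: in ring B (C5–C10) the oxygenated carbons C6 and C9 are para and C8 and C10 each carry a methyl group, the pattern of 2,6-dimethyl-1,4-benzoquinone, whose two equivalent C(Me)=CH alkenes become C10=C5 and C8=C7.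
4. Key disconnection: C1–C10 and C4–C5 of ring A (C1–C5, C10) by a catalytic enantioselective [4+2] addition of a 4,4-dimethyl diene to the quinone. The diene carries a 2-silyloxy activating group because the parent 4-methylpenta-1,3-diene is a poor Diels–Alder partner; the extra oxygen is removed later through the enol triflate.
5. Ring order: ring B is purchased (quinone), then ring A (cycloaddition), the oxolane (through the spirolactone), the cyclobutanone, and last the butyrolactone.

Key step: step 2

Remarks (conventions and assumptions)
- Labdane numbering throughout: ring A = C1–C5 and C10 (gem-dimethyl on C4), ring B = C5–C10; β is the face of the C10 methyl group.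
- Step 2: the (R)-catalyst is assigned by analogy with the way this catalyst type delivers dienes to acrylates and quinones bound through an α-C–H···O contact. The assignment is not secure, so if the first run gives the mirror-image adduct the (S)-catalyst is used with no other change.
- Step 14: the sense of induction cannot be predicted for this spiro ether from simple 3,3-disubstituted cyclobutanones. (S)-t-BuPHOX is written; its enantiomer is used if the first run favours the 13-epimer.

**Route**

Step 1
Reactants: 1 mesityl oxide (4-methylpent-3-en-2-one)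
Product: 3 4-methyl-2-(triisopropylsilyloxy)penta-1,3-diene, via lithium dienolate 2 (not isolated)
Conditions: LiN(i-Pr)2, THF, −78 °C; then TIPSOTf, −78 → 0 °C
Reagents that add atoms: triisopropylsilyl triflate, CC(C)[Si](C(C)C)(C(C)C)OS(=O)(=O)C(F)(F)F
Why: Kinetic deprotonation of the acetyl methyl group gives the cross-conjugated lithium enolate, and its O-silylation (silyl enol ether formation) places the oxygen on the carbon that becomes C2 and leaves the CH2 terminus as the nucleophilic end.

Step 2
Reactants: 3 4-methyl-2-(triisopropylsilyloxy)penta-1,3-diene; 4 2,6-dimethyl-1,4-benzoquinone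
Product: 5 cis-fused cycloadduct: decalin with C6 and C9 ketones, C7=C8 alkene, methyls on C8 and C10, gem-dimethyl on C4, C2=C3 triisopropylsilyl enol ether, H5 and C10 methyl both β
Conditions: (R)-oxazaborolidinium triflimide [(R)-1-(2-methylphenyl)-3,3-diphenyltetrahydro-1H,3H-pyrrolo[1,2-c][1,3,2]oxazaborole·HNTf2, made in situ with slightly less than 1 equiv Tf2NH] (20 mol %), CH2Cl2, −78 → −40 °C
Reagents that add atoms: none
Why: The cationic boron Lewis acid binds the C6 carbonyl, the one flanked by two vinylic C–H groups, so that C10 is the β-carbon of the activated enone; the silyloxy-activated CH2 terminus bonds to C10 first and the dimethyl terminus then closes onto C5, either as a concerted but strongly asynchronous [4+2] addition or, at the limit, as a Mukaiyama–Michael addition followed by Michael closure of the enolate onto the silyloxocarbenium-activated enone, whose C2–C3 bond is free to rotate, which is what the hydrocarbon diene lacks. The closest known reaction type is the oxazaborolidinium-catalysed Diels–Alder reaction of 2-triisopropylsilyloxybuta-1,3-diene with methyl-substituted 1,4-benzoquinones. Ring A is closed as a six-membered carbocycle by suprafacial addition across C5=C10 (in the stepwise limit a 6-endo-trig Michael closure), which gives the cis ring fusion. C10 is the only stereocentre that has to be set here and is controlled by the catalyst, whose aryl group shields one face of the bound C5=C10 alkene; C5 follows as cis and is corrected in step 3. The step needs regiocontrol and one enantioface: the first is secured twice, by the C10 methyl (β-carbon of the activated enone) and by the polarisation of the diene, which also avoids joining two quaternary carbons, and the symmetry of the quinone removes any choice between its two alkenes.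

Step 3
Reactants: 5 cis-fused cycloadduct
Product: 7 trans-fused 6,9-dione with 5α-H and 8α-methyl and the C2 silyl enol ether retained, via cis-fused saturated dione 6 (not isolated)
Conditions: H2 (1 atm), Pd/C, EtOAc, 23 °C; filter; then KOt-Bu (0.3 equiv), t-BuOH–THF, 23–40 °C
Reagents that add atoms: none
Why: Catalytic hydrogenation saturates the electron-poor C7=C8 bond while the hindered silyl enol ether should survive, and enolate equilibration with a non-nucleophilic alkoxide then moves H5 to the α face (trans-decalin) and the C8 methyl to the equatorial α position, which avoids an 8β-methyl/10β-methyl 1,3-diaxial contact.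

Step 4
Reactants: 7 trans-fused 6,9-dione
Product: 8 6β-hydroxy-9-ketone (axial alcohol; silyl enol ether retained)
Conditions: NaBH4, THF–MeOH, −20 → 0 °C
Reagents that add atoms: none
Why: Hydride reduction should take only the C6 ketone (C9 lies between quaternary C10 and substituted C8), and hydride arrives from the α face because the β face is blocked by the syn-axial 4β- and 10β-methyl groups, giving the 6β-alcohol.

Step 5
Reactants: 8 6β-hydroxy-9-ketone
Product: 9 6β-(tert-butyldimethylsilyloxy)-9-ketone
Conditions: TBSOTf, 2,6-lutidine, CH2Cl2, 0 → 23 °C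
Reagents that add atoms: tert-butyldimethylsilyl triflate, CC(C)(C)[Si](C)(C)OS(=O)(=O)C(F)(F)F
Why: Silyl triflate silylation is strong enough for the hindered axial alcohol and gives a group that tolerates the ylide, alkoxide, titanium and zinc steps ahead.

Step 6
Reactants: 9 6β-silyloxy-9-ketone with C2 silyl enol ether
Product: 10 C2 enol triflate (C2=C3)
Conditions: CsF, PhNTf2, DME, 23 °C
Reagents that add atoms: N-phenylbis(trifluoromethanesulfonimide), O=S(=O)(N(c1ccccc1)S(=O)(=O)C(F)(F)F)C(F)(F)F
Why: Fluoride cleaves the enol silane to the regiodefined C2 enolate, which is O-sulfonylated in situ (enol triflate formation); with C6 already reduced and protected, retro-Michael opening of ring A is not possible and the only other acidic position, C8–H, is hindered.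

Step 7
Reactants: 10 C2 enol triflate
Product: 11 6β-(tert-butyldimethylsilyloxy)-8α-methyl-9-ketone with saturated ring A
Conditions: H2 (1 atm), PtO2, Na2CO3, EtOAc–EtOH, 23 °C
Reagents that add atoms: none
Why: Hydrogenolysis of the enol triflate C–O bond and hydrogenation of the resulting C2=C3 alkene (ketone deoxygenation through the enol triflate) removes the activating oxygen; the hindered C9 ketone and the silyl ether should be inert and the carbonate buffers the triflic acid.

Step 8
Reactants: 11 9-ketone
Product: 12 9(11)-exocyclic methylene compound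
Conditions: Ph3PCH3Br, KOt-Bu, toluene, 100 °C
Reagents that add atoms: methyltriphenylphosphonium bromide, C[P+](c1ccccc1)(c1ccccc1)c1ccccc1.[Br-]
Why: Wittig methylenation under salt-free, hot conditions is the standard answer for α-quaternary cyclohexanones, and C8 stays in its thermodynamic equatorial configuration under the basic conditions.

Step 9
Reactants: 12 9(11)-methylene compound
Product: 13 9α,11-spiro-epoxide (oxygen α and axial, C11 β and equatorial)
Conditions: mCPBA, NaHCO3, CH2Cl2, 0 °C
Reagents that add atoms: 3-chloroperbenzoic acid, OOC(=O)c1cccc(Cl)c1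
Why: Prilezhaev epoxidation should occur on the α face, away from the axial C10 methyl on the neighbouring carbon, which sets C9 with the oxygen α.

Step 10
Reactants: 13 9α,11-spiro-epoxide
Product: 14 α-ethoxycarbonyl C9 spiro-γ-lactone (C9–C11–C12–C13(=O)–O; C12 epimers)
Conditions: CH2(CO2Et)2, NaOEt, EtOH, reflux; then AcOH
Reagents that add atoms: diethyl malonate, CCOC(=O)CC(=O)OCC
Why: SN2 opening of the epoxide at the primary C11 by malonate followed by lactonisation of the C9 alkoxide onto an ester is the sequence used for hindered steroidal 17-spiro-epoxides, and it leaves the C9 configuration untouched.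

Step 11
Reactants: 14 α-ethoxycarbonyl spirolactone
Product: 15 C9 spiro-γ-lactone
Conditions: LiCl, H2O, DMSO, 150 °C
Reagents that add atoms: none
Why: Krapcho dealkoxycarbonylation removes the extra ester under neutral conditions that the silyl ether and lactone tolerate.

Step 12
Reactants: 15 C9 spiro-γ-lactone
Product: 16 13-methylene oxolane (exocyclic enol ether spiro-fused at C9)
Conditions: Cp2TiMe2, toluene, 65 °C, dark; filtration through basic alumina
Reagents that add atoms: dimethyltitanocene, [CH3-].[CH3-].[Ti+4].[cH-]1cccc1.[cH-]1cccc1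
Why: Petasis methylenation converts lactones into exocyclic enol ethers without acid, which matters because this enol ether isomerises easily to the endocyclic form.

Step 13
Reactants: 16 13-methylene oxolane
Product: 18 C13 spirocyclobutanone (3-oxocyclobutane spiro-fused at C13), via dichlorocyclobutanone 17 (not isolated)
Conditions: Cl3CCOCl, Zn–Cu, DME–Et2O, 23 °C; filter; then Zn, AcOH, 23 °C
Reagents that add atoms: trichloroacetyl chloride, ClC(=O)C(Cl)(Cl)Cl
Why: Dichloroketene [2+2] cycloaddition to the enol ether joins the ketene carbonyl carbon to the CH2 terminus and CCl2 to C13 (as with exocyclic glycal enol ethers), and zinc dechlorination then converts both C13 epimers of 17 into the same ketone 18, in which C13 carries two identical CH2C(=O) arms and is not yet stereogenic, so the facial selectivity of the cycloaddition is irrelevant.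

Step 14
Reactants: 18 C13 spirocyclobutanone
Product: 19 6-O-TBS-6-deacetyl derivative of the target ((13S) spiro-γ-lactone)
Conditions: PdCl2(PhCN)2 (5 mol %), (S)-t-BuPHOX (7 mol %), AgSbF6 (10 mol %), 30% aq H2O2, THF, −60 → −20 °C
Reagents that add atoms: hydrogen peroxide, OO
Why: Catalytic asymmetric Baeyer–Villiger desymmetrisation of a 3,3-disubstituted cyclobutanone sets C13, the chiral cationic palladium–phosphinooxazoline complex choosing which of the two diastereotopic methylenes migrates; migration of the methylene on the C10 face of the oxolane gives the required (13S) centre, the substrate itself being almost unbiased because C13 lies on a local pseudo-mirror plane through C9, and the minor 13-epimer is to be removed by chromatography.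

Step 15
Reactants: 19 6-O-TBS-6-deacetyl derivative of the target
Product: 20 6-deacetyl derivative of the target (6β-alcohol)
Conditions: HF·pyridine, pyridine–THF, 0 → 23 °C
Reagents that add atoms: none
Why: Buffered fluoride desilylation removes the hindered silyl ether without the basic conditions that would trigger β-elimination (retro-oxa-Michael) of the β-alkoxy lactone.

Step 16
Reactants: 20 6-deacetyl derivative of the target
Product: 21 target
Conditions: Ac2O, DMAP, pyridine, 40 °C
Reagents that add atoms: acetic anhydride, CC(=O)OC(C)=O
Why: DMAP-catalysed acylation (Steglich-type nucleophilic catalysis) esterifies the hindered axial 6β-alcohol under weakly basic conditions that leave the spiro ether and lactone intact.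

**Compound list**
1 | mesityl oxide | CC(=O)C=C(C)C | starting material
2 | lithium 4-methylpenta-1,3-dien-2-olate | [Li+].[O-]C(=C)C=C(C)C | intermediate
3 | 4-methyl-2-(triisopropylsilyloxy)penta-1,3-diene | C=C(O[Si](C(C)C)(C(C)C)C(C)C)C=C(C)C | intermediate
4 | 2,6-dimethyl-1,4-benzoquinone | CC1=CC(=O)C=C(C)C1=O | starting material
5 | cis-fused ene-dione cycloadduct with C2 silyl enol ether | O=C1C=C(C)C(=O)[C@@]2(C)CC(O[Si](C(C)C)(C(C)C)C(C)C)=CC(C)(C)[C@@H]12 | intermediate
6 | cis-fused saturated dione (C8 epimers) | O=C1CC(C)C(=O)[C@@]2(C)CC(O[Si](C(C)C)(C(C)C)C(C)C)=CC(C)(C)[C@@H]12 | intermediate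
7 | trans-fused 6,9-dione, 8α-methyl, C2 silyl enol ether | O=C1C[C@@H](C)C(=O)[C@@]2(C)CC(O[Si](C(C)C)(C(C)C)C(C)C)=CC(C)(C)[C@H]12 | intermediate
8 | 6β-hydroxy-9-ketone | O[C@@H]1C[C@@H](C)C(=O)[C@@]2(C)CC(O[Si](C(C)C)(C(C)C)C(C)C)=CC(C)(C)[C@H]12 | intermediate
9 | 6β-TBS ether of 8 | CC(C)(C)[Si](C)(C)O[C@@H]1C[C@@H](C)C(=O)[C@@]2(C)CC(O[Si](C(C)C)(C(C)C)C(C)C)=CC(C)(C)[C@H]12 | intermediate
10 | C2 enol triflate | CC(C)(C)[Si](C)(C)O[C@@H]1C[C@@H](C)C(=O)[C@@]2(C)CC(OS(=O)(=O)C(F)(F)F)=CC(C)(C)[C@H]12 | intermediate
11 | 6β-silyloxy-8α-methyl-9-ketone, ring A saturated | CC(C)(C)[Si](C)(C)O[C@@H]1C[C@@H](C)C(=O)[C@@]2(C)CCCC(C)(C)[C@H]12 | intermediate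
12 | 9(11)-methylene compound | CC(C)(C)[Si](C)(C)O[C@@H]1C[C@@H](C)C(=C)[C@@]2(C)CCCC(C)(C)[C@H]12 | intermediate
13 | 9α,11-spiro-epoxide | CC(C)(C)[Si](C)(C)O[C@@H]1C[C@@H](C)[C@]2(CO2)[C@@]2(C)CCCC(C)(C)[C@H]12 | intermediate
14 | α-ethoxycarbonyl C9 spirolactone (C12 epimers) | CC(C)(C)[Si](C)(C)O[C@@H]1C[C@@H](C)[C@]2(CC(C(=O)OCC)C(=O)O2)[C@@]2(C)CCCC(C)(C)[C@H]12 | intermediate
15 | C9 spiro-γ-lactone | CC(C)(C)[Si](C)(C)O[C@@H]1C[C@@H](C)[C@]2(CCC(=O)O2)[C@@]2(C)CCCC(C)(C)[C@H]12 | intermediate
16 | 13-methylene oxolane | CC(C)(C)[Si](C)(C)O[C@@H]1C[C@@H](C)[C@]2(CCC(=C)O2)[C@@]2(C)CCCC(C)(C)[C@H]12 | intermediate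
17 | dichlorocyclobutanone (both C13 epimers) | CC(C)(C)[Si](C)(C)O[C@@H]1C[C@@H](C)[C@]2(CCC3(CC(=O)C3(Cl)Cl)O2)[C@@]2(C)CCCC(C)(C)[C@H]12 | intermediate
18 | C13 spirocyclobutanone | CC(C)(C)[Si](C)(C)O[C@@H]1C[C@@H](C)[C@]2(CCC3(CC(=O)C3)O2)[C@@]2(C)CCCC(C)(C)[C@H]12 | intermediate
19 | 6-O-TBS-6-deacetyl derivative of the target | CC(C)(C)[Si](C)(C)O[C@@H]1C[C@@H](C)[C@]2(CC[C@]3(COC(=O)C3)O2)[C@@]2(C)CCCC(C)(C)[C@H]12 | intermediate
20 | 6-deacetyl derivative of the target | O[C@@H]1C[C@@H](C)[C@]2(CC[C@]3(COC(=O)C3)O2)[C@@]2(C)CCCC(C)(C)[C@H]12 | intermediate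
21 | target | CC(=O)O[C@@H]1C[C@@H](C)[C@]2(CC[C@]3(COC(=O)C3)O2)[C@@]2(C)CCCC(C)(C)[C@H]12 | target

**Step count and risks**
Total steps: 16. Longest linear sequence: 16 (from mesityl oxide 1; quinone 4 enters at step 2).

Step 2 (most likely to fail). After the first C–C bond at C10, ring closure onto the dimethyl-bearing terminus may stall, or the acidic catalyst may protodesilylate the enol silane; the higher temperature this hindered diene needs may also erode facial control. Fallback, setting out from 3 and 4 and returning at 5: the annulation is split into two separately optimised bond formations. The chiral catalyst is used at −78 °C only for the Mukaiyama–Michael addition, which after silyl transfer should give the open-chain silyl dienol ether 2,6-dimethyl-6-(4-methyl-2-oxopent-3-en-1-yl)-4-(triisopropylsilyloxy)cyclohexa-2,4-dien-1-one F1. Ring A is then closed with an achiral strong Lewis acid (TMSNTf2, 10 mol %, CH2Cl2, −40 °C, or AlBr3/AlMe3) by intramolecular Mukaiyama–Michael addition of the C5=C6 enol silane to the β,β-dimethyl enone with silyl transfer to the C2 oxygen, which gives 5.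

Step 14. The catalyst may discriminate poorly between the two diastereotopic methylenes of this spiro ether, so that the C13 epimers form without useful preference. Fallback, setting out from 16 and returning at 19: C13 is set in the cycloaddition and read out by a regiocontrolled migration instead. The dichloroketene adduct is isolated rather than dechlorinated and its C13 epimers are separated by chromatography. The epimer with CCl2 on the C8 face of the oxolane, dichlorocyclobutanone F2, is oxidised with mCPBA/NaHCO3, where only the unchlorinated methylene migrates, to give the α,α-dichloro-γ-lactone F3. Zn/AcOH then removes both chlorines to give 19.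

Step 10. Attack at the neopentyl-type C11 may be too slow, so that base-induced isomerisation of the epoxide to an allylic alcohol takes over. Fallback, setting out from 12 and returning at 15: the C11–C12 bond is made by olefination instead of substitution. OsO4 (cat.)/NMO dihydroxylates 12 from the α face to the 9α,11-diol F4. SO3·pyridine/DMSO/Et3N oxidises the primary alcohol to the 9α-hydroxy-11-aldehyde F5. Ph3P=CHCO2Et in hot toluene gives the (E)-enoate F6. H2 over Pd/C gives the saturated hydroxy ester F7, which lactonises with TsOH in warm toluene to 15.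

Further compounds
F1 | step 2 | 2,6-dimethyl-6-(4-methyl-2-oxopent-3-en-1-yl)-4-(triisopropylsilyloxy)cyclohexa-2,4-dien-1-one | CC(C)=CC(=O)C[C@@]1(C)C=C(O[Si](C(C)C)(C(C)C)C(C)C)C=C(C)C1=O
F2 | step 14 | dichlorocyclobutanone, single C13 epimer with CCl2 on the C8 face | CC(C)(C)[Si](C)(C)O[C@@H]1C[C@@H](C)[C@]2(CC[C@]3(CC(=O)C3(Cl)Cl)O2)[C@@]2(C)CCCC(C)(C)[C@H]12
F3 | step 14 | 14,14-dichloro derivative of 19 | CC(C)(C)[Si](C)(C)O[C@@H]1C[C@@H](C)[C@]2(CC[C@]3(COC(=O)C3(Cl)Cl)O2)[C@@]2(C)CCCC(C)(C)[C@H]12
F4 | step 10 | 9α,11-diol | CC(C)(C)[Si](C)(C)O[C@@H]1C[C@@H](C)[C@](O)(CO)[C@@]2(C)CCCC(C)(C)[C@H]12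
F5 | step 10 | 9α-hydroxy-11-aldehyde | CC(C)(C)[Si](C)(C)O[C@@H]1C[C@@H](C)[C@](O)(C=O)[C@@]2(C)CCCC(C)(C)[C@H]12
F6 | step 10 | (E)-9α-hydroxy enoate | CC(C)(C)[Si](C)(C)O[C@@H]1C[C@@H](C)[C@](O)(/C=C/C(=O)OCC)[C@@]2(C)CCCC(C)(C)[C@H]12
F7 | step 10 | saturated 9α-hydroxy ethyl ester | CC(C)(C)[Si](C)(C)O[C@@H]1C[C@@H](C)[C@](O)(CCC(=O)OCC)[C@@]2(C)CCCC(C)(C)[C@H]12
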